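**Retrosynthetic overview**
- The target is achiral and all 42 carbons sit in seven benzene rings that can be bought, so no ring is built and no C–C bond is made; the strategic bonds are the six C(aryl)–O bonds.
- Each ether joins two innately nucleophilic partners (a phenol oxygen and an electron-rich aryl carbon). The aryl carbon is therefore used with reversed polarity, as an aryl cation equivalent: an aryl(2,4,6-trimethoxyphenyl)iodonium salt that arylates a phenoxide without metal.
- Key step: the most hindered ether (ring D oxygen to ring E) is made first, on monomers, from 4-iodo-2,6-dimethoxyphenoxide and an ortho-silyloxy iodonium salt. The untouched C–I bond is then oxidised to the next iodonium centre (iodine relay), giving a two-ring D–E reagent.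
- Rings are joined in the order D+E (reagent), then A → B → C → (D–E) → F → G. Each chain cycle is fluoride unmasking of a silyl ether plus O-arylation in one pot; the ring B/F and ring C/E reagents each serve twice.
- Last step: cleavage of all eighteen methyl ethers.

Notation: rings A–G are lettered along the chain from the 2,4,6-trihydroxyphenoxy end (A) to the 3,4,5-trihydroxyphenoxy end (G); TMP = 2,4,6-trimethoxyphenyl; TIPS = triisopropylsilyl; dtbpy = 4,4'-di-tert-butyl-2,2'-bipyridine.

Assumption: the SMILES has no stereocentre and the ethers rotate freely, so no stereocontrol is needed; the four phenols and the iodide used as starting materials are taken as catalogue items.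

**Arylating reagents**

Step 1
Reactants: 1 5-iodo-1,2,3-trimethoxybenzene
Product: 3 (3,4,5-trimethoxyphenyl)(2,4,6-trimethoxyphenyl)iodonium tosylate (ring G reagent), via aryliodine diacetate 2 (not isolated)
Conditions: mCPBA (1.1 equiv), AcOH–CH2Cl2, rt, 3 h; then 1,3,5-trimethoxybenzene (1.1 equiv), TsOH·H2O (1.05 equiv), CF3CH2OH, 0 °C to rt; precipitate from Et2O–pentane
Reagents that add atoms: 1,3,5-trimethoxybenzene COc1cc(OC)cc(OC)c1; p-toluenesulfonic acid monohydrate Cc1ccc(cc1)S(=O)(=O)O.O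
Why: Peracid oxidation of the aryl iodide to the aryliodine diacetate, then acid-promoted electrophilic aromatic substitution on 1,3,5-trimethoxybenzene (Koser-type diaryliodonium synthesis), gives a bench-stable aryl cation equivalent whose TMP ligand is too electron-rich to be transferred.

Step 2
Reactants: 4 2,3-dimethoxyphenol
Product: 5 (2,3-dimethoxyphenoxy)triisopropylsilane
Conditions: TIPSOTf (1.2 equiv), 2,6-lutidine (1.5 equiv), CH2Cl2, 0 °C to rt
Reagents that add atoms: triisopropylsilyl triflate CC(C)[Si](OS(=O)(=O)C(F)(F)F)(C(C)C)C(C)C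
Why: Standard silyl ether protection; the bulky TIPS group resists phenoxides but is removed by fluoride in the chain-growth steps.

Step 3
Reactants: 5 (2,3-dimethoxyphenoxy)triisopropylsilane
Product: 7 (5-iodo-2,3-dimethoxyphenoxy)triisopropylsilane, via arylboronic pinacol ester 6 (not isolated)
Conditions: [Ir(OMe)(cod)]2 (1.5 mol%), dtbpy (3 mol%), B2pin2 (1.0 equiv), THF, 80 °C; then CuI (10 mol%), 1,10-phenanthroline (20 mol%), KI (1.5 equiv), MeOH–H2O 4:1, air, 80 °C
Reagents that add atoms: potassium iodide [K+].[I-]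
Why: Sterically controlled iridium-catalysed C–H borylation attacks the only C–H with no ortho substituent (C5), and copper-catalysed aerobic iododeboronation in the same pot replaces boron by iodine at that carbon.

Step 4
Reactants: 7 (5-iodo-2,3-dimethoxyphenoxy)triisopropylsilane
Product: 9 [3,4-dimethoxy-5-(triisopropylsilyloxy)phenyl](2,4,6-trimethoxyphenyl)iodonium tosylate (ring B/F reagent), via aryliodine diacetate 8 (not isolated)
Conditions: mCPBA (1.1 equiv), AcOH–CH2Cl2, rt; then 1,3,5-trimethoxybenzene (1.1 equiv), TsOH·H2O (1.05 equiv), CF3CH2OH, 0 °C to rt; precipitate from Et2O–pentane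
Reagents that add atoms: 1,3,5-trimethoxybenzene COc1cc(OC)cc(OC)c1; p-toluenesulfonic acid monohydrate Cc1ccc(cc1)S(=O)(=O)O.O
Why: Same iodine oxidation and Koser-type diaryliodonium synthesis as step 1; the hindered aryl TIPS ether survives the brief exposure to one equivalent of sulfonic acid.

Step 5
Reactants: 10 2,3,4-trimethoxyphenol
Product: 11 6-iodo-2,3,4-trimethoxyphenol
Conditions: NIS (1.02 equiv), MeCN, −10 °C to rt, dark
Reagents that add atoms: N-iodosuccinimide O=C1CCC(=O)N1I
Why: Electrophilic aromatic iodination is directed ortho to the free hydroxyl (its para position carries OMe), giving the 6-iodo isomer.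

Step 6
Reactants: 11 6-iodo-2,3,4-trimethoxyphenol
Product: 12 (6-iodo-2,3,4-trimethoxyphenoxy)triisopropylsilane
Conditions: TIPSOTf (1.3 equiv), 2,6-lutidine (1.6 equiv), CH2Cl2, 0 °C to rt
Reagents that add atoms: triisopropylsilyl triflate CC(C)[Si](OS(=O)(=O)C(F)(F)F)(C(C)C)C(C)C
Why: Silyl ether protection of a doubly ortho-substituted phenol, for which the silyl triflate is reactive enough.

Step 7
Reactants: 12 (6-iodo-2,3,4-trimethoxyphenoxy)triisopropylsilane
Product: 14 [3,4,5-trimethoxy-2-(triisopropylsilyloxy)phenyl](2,4,6-trimethoxyphenyl)iodonium tosylate (ring C/E reagent), via aryliodine diacetate 13 (not isolated)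
Conditions: mCPBA (1.1 equiv), AcOH–CH2Cl2, 0 °C to rt; then 1,3,5-trimethoxybenzene (1.2 equiv), TsOH·H2O (1.05 equiv), CF3CH2OH, 0 °C; precipitate from Et2O–pentane
Reagents that add atoms: 1,3,5-trimethoxybenzene COc1cc(OC)cc(OC)c1; p-toluenesulfonic acid monohydrate Cc1ccc(cc1)S(=O)(=O)O.O
Why: Same Koser-type diaryliodonium synthesis; it gives the reagent that delivers a pentaoxygenated ring with its second ether oxygen already in place as an ortho TIPS ether.

Step 8
Reactants: 15 2,6-dimethoxyphenol (syringol)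
Product: 16 4-iodo-2,6-dimethoxyphenol
Conditions: NIS (1.0 equiv), CF3CO2H (10 mol%), MeCN, 0 °C
Reagents that add atoms: N-iodosuccinimide O=C1CCC(=O)N1I
Why: Electrophilic aromatic iodination para to the phenolic hydroxyl of syringol.

Step 9
Reactants: 16 4-iodo-2,6-dimethoxyphenol; 14 ring C/E reagent
Product: 18 5-iodo-1,3-dimethoxy-2-[3,4,5-trimethoxy-2-(triisopropylsilyloxy)phenoxy]benzene (ring D–E iodide), via potassium phenoxide 17 (not isolated)
Conditions: KOtBu (1.0 equiv), THF, 0 °C, 15 min; then 14 (1.15 equiv), rt to 45 °C, 12 h, argon, dark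
Reagents that add atoms: none
Why: Key step: metal-free O-arylation of a phenoxide by an unsymmetrical diaryliodonium salt (ligand coupling at trivalent iodine) joins two innately nucleophilic partners, transfers the mono-ortho-substituted aryl in preference to the more electron-rich TMP ligand, and leaves the C–I bond untouched for the relay.

Step 10
Reactants: 18 ring D–E iodide
Product: 20 {3,5-dimethoxy-4-[3,4,5-trimethoxy-2-(triisopropylsilyloxy)phenoxy]phenyl}(2,4,6-trimethoxyphenyl)iodonium tosylate (ring D–E reagent), via aryliodine diacetate 19 (not isolated)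
Conditions: mCPBA (1.05 equiv), AcOH–CH2Cl2, 0 °C to rt; then 1,3,5-trimethoxybenzene (1.5 equiv), TsOH·H2O (1.05 equiv), CF3CH2OH, 0 °C; precipitate from Et2O–pentane
Reagents that add atoms: 1,3,5-trimethoxybenzene COc1cc(OC)cc(OC)c1; p-toluenesulfonic acid monohydrate Cc1ccc(cc1)S(=O)(=O)O.O
Why: Same Koser-type diaryliodonium synthesis; iodine is oxidised much faster than the alkoxy rings, and the excess 1,3,5-trimethoxybenzene present when the acid is added outcompetes the flanked ring E C–H for the electrophilic iodine.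

**Chain assembly**

Step 11
Reactants: 21 2,4,6-trimethoxyphenol; 9 ring B/F reagent
Product: 23 [2,3-dimethoxy-5-(2,4,6-trimethoxyphenoxy)phenoxy]triisopropylsilane (ring A–B silyl ether), via potassium phenoxide 22 (not isolated)
Conditions: KOtBu (1.0 equiv), THF, 0 °C; then 9 (1.2 equiv), rt, 6 h, argon
Reagents that add atoms: none
Why: Metal-free phenoxide O-arylation with a diaryliodonium salt; the unhindered, electronically neutral 3,4,5-trioxygenated aryl is transferred and the TIPS ether is inert to the stoichiometric phenoxide.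

Step 12
Reactants: 23 ring A–B silyl ether; 14 ring C/E reagent
Product: 25 {2-[2,3-dimethoxy-5-(2,4,6-trimethoxyphenoxy)phenoxy]-4,5,6-trimethoxyphenoxy}triisopropylsilane (ring A–B–C silyl ether), via tetrabutylammonium phenoxide 24 (not isolated)
Conditions: TBAF (1.0 M in THF, 1.0 equiv), THF, 0 °C, 20 min; then 14 (1.3 equiv), rt to 40 °C, argon
Reagents that add atoms: none
Why: Fluoride desilylation gives a naked phenoxide that is O-arylated in the same pot by ligand coupling at trivalent iodine, installing ring C with its next oxygen already masked as a TIPS ether.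

Step 13
Reactants: 25 ring A–B–C silyl ether; 20 ring D–E reagent
Product: 27 ring A–B–C–D–E pentamer silyl ether (the unmasked ring C oxygen of 25 bonded to the former iodonium carbon of 20; all other oxygens OMe; ring E keeps its ortho OTIPS), via tetrabutylammonium phenoxide 26 (not isolated)
Conditions: TBAF (1.0 M in THF, 1.0 equiv), THF, 0 °C, 20 min; then 20 (1.2 equiv), rt to 40 °C, argon
Reagents that add atoms: none
Why: Fluoride desilylation then diaryliodonium O-arylation; the hindered ring C phenoxide meets an unhindered iodonium carbon, and since all fluoride is consumed before 20 is added its own TIPS ether survives, so two rings are added at once.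

Step 14
Reactants: 27 pentamer silyl ether; 9 ring B/F reagent
Product: 29 ring A–B–C–D–E–F hexamer silyl ether (ring E oxygen bonded to the 3,4-dimethoxy-5-(triisopropylsilyloxy)phenyl ring F), via tetrabutylammonium phenoxide 28 (not isolated)
Conditions: TBAF (1.0 M in THF, 1.0 equiv), THF, 0 °C, 20 min; then 9 (1.3 equiv), rt to 40 °C, argon
Reagents that add atoms: none
Why: Fluoride desilylation then metal-free diaryliodonium O-arylation of the doubly ortho-substituted ring E phenoxide by the unhindered ring F aryl.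

Step 15
Reactants: 29 hexamer silyl ether; 3 ring G reagent
Product: 31 octadecamethyl ether of the target (heptamer with all eighteen OH as OMe), via tetrabutylammonium phenoxide 30 (not isolated)
Conditions: TBAF (1.0 M in THF, 1.0 equiv), THF, 0 °C, 20 min; then 3 (1.3 equiv), rt, argon
Reagents that add atoms: none
Why: Fluoride desilylation then metal-free diaryliodonium O-arylation by the 3,4,5-trimethoxyphenyl group closes the chain with ring G.

Step 16
Reactants: 31 octadecamethyl ether
Product: 32 CNP0137585.0 (target, eighteen free OH)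
Conditions: BBr3 (1.0 M in CH2Cl2, 45 equiv), CH2Cl2, −78 °C to rt, 36 h; ice-water quench; EtOAc extraction; Sephadex LH-20 (MeOH), all under argon
Reagents that add atoms: none
Why: Lewis-acid ether cleavage (bromide attacks the boron-activated O-methyl groups) removes all eighteen methyl groups while diaryl ethers are inert, and the water quench (not methanol) avoids acid-catalysed re-etherification of the phloroglucinol-type rings.

**Compound list**
1 | 5-iodo-1,2,3-trimethoxybenzene | COc1cc(I)cc(OC)c1OC | starting material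
2 | 5-(diacetoxyiodo)-1,2,3-trimethoxybenzene | COc1cc(cc(OC)c1OC)I(OC(C)=O)OC(C)=O | intermediate (not isolated)
3 | (3,4,5-trimethoxyphenyl)(2,4,6-trimethoxyphenyl)iodonium tosylate | COc1cc(cc(OC)c1OC)[I+]c1c(OC)cc(OC)cc1OC.Cc1ccc(cc1)S(=O)(=O)[O-] | intermediate
4 | 2,3-dimethoxyphenol | COc1cccc(O)c1OC | starting material
5 | (2,3-dimethoxyphenoxy)triisopropylsilane | COc1cccc(O[Si](C(C)C)(C(C)C)C(C)C)c1OC | intermediate
6 | 2-[3,4-dimethoxy-5-(triisopropylsilyloxy)phenyl]-4,4,5,5-tetramethyl-1,3,2-dioxaborolane | COc1cc(cc(O[Si](C(C)C)(C(C)C)C(C)C)c1OC)B1OC(C)(C)C(C)(C)O1 | intermediate (not isolated)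
7 | (5-iodo-2,3-dimethoxyphenoxy)triisopropylsilane | COc1cc(I)cc(O[Si](C(C)C)(C(C)C)C(C)C)c1OC | intermediate
8 | [5-(diacetoxyiodo)-2,3-dimethoxyphenoxy]triisopropylsilane | COc1cc(cc(O[Si](C(C)C)(C(C)C)C(C)C)c1OC)I(OC(C)=O)OC(C)=O | intermediate (not isolated)
9 | [3,4-dimethoxy-5-(triisopropylsilyloxy)phenyl](2,4,6-trimethoxyphenyl)iodonium tosylate | COc1cc(cc(O[Si](C(C)C)(C(C)C)C(C)C)c1OC)[I+]c1c(OC)cc(OC)cc1OC.Cc1ccc(cc1)S(=O)(=O)[O-] | intermediate
10 | 2,3,4-trimethoxyphenol | COc1ccc(O)c(OC)c1OC | starting material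
11 | 6-iodo-2,3,4-trimethoxyphenol | COc1cc(I)c(O)c(OC)c1OC | intermediate
12 | (6-iodo-2,3,4-trimethoxyphenoxy)triisopropylsilane | COc1cc(I)c(O[Si](C(C)C)(C(C)C)C(C)C)c(OC)c1OC | intermediate
13 | [6-(diacetoxyiodo)-2,3,4-trimethoxyphenoxy]triisopropylsilane | COc1cc(I(OC(C)=O)OC(C)=O)c(O[Si](C(C)C)(C(C)C)C(C)C)c(OC)c1OC | intermediate (not isolated)
14 | [3,4,5-trimethoxy-2-(triisopropylsilyloxy)phenyl](2,4,6-trimethoxyphenyl)iodonium tosylate | COc1cc([I+]c2c(OC)cc(OC)cc2OC)c(O[Si](C(C)C)(C(C)C)C(C)C)c(OC)c1OC.Cc1ccc(cc1)S(=O)(=O)[O-] | intermediate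
15 | 2,6-dimethoxyphenol | COc1cccc(OC)c1O | starting material
16 | 4-iodo-2,6-dimethoxyphenol | COc1cc(I)cc(OC)c1O | intermediate
17 | potassium 4-iodo-2,6-dimethoxyphenoxide | COc1cc(I)cc(OC)c1[O-].[K+] | intermediate (not isolated)
18 | 5-iodo-1,3-dimethoxy-2-[3,4,5-trimethoxy-2-(triisopropylsilyloxy)phenoxy]benzene | COc1cc(I)cc(OC)c1Oc1cc(OC)c(OC)c(OC)c1O[Si](C(C)C)(C(C)C)C(C)C | intermediate
19 | 5-(diacetoxyiodo)-1,3-dimethoxy-2-[3,4,5-trimethoxy-2-(triisopropylsilyloxy)phenoxy]benzene | COc1cc(cc(OC)c1Oc1cc(OC)c(OC)c(OC)c1O[Si](C(C)C)(C(C)C)C(C)C)I(OC(C)=O)OC(C)=O | intermediate (not isolated)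
20 | {3,5-dimethoxy-4-[3,4,5-trimethoxy-2-(triisopropylsilyloxy)phenoxy]phenyl}(2,4,6-trimethoxyphenyl)iodonium tosylate | COc1cc(cc(OC)c1Oc1cc(OC)c(OC)c(OC)c1O[Si](C(C)C)(C(C)C)C(C)C)[I+]c1c(OC)cc(OC)cc1OC.Cc1ccc(cc1)S(=O)(=O)[O-] | intermediate
21 | 2,4,6-trimethoxyphenol | COc1cc(OC)c(O)c(OC)c1 | starting material
22 | potassium 2,4,6-trimethoxyphenoxide | COc1cc(OC)c([O-])c(OC)c1.[K+] | intermediate (not isolated)
23 | [2,3-dimethoxy-5-(2,4,6-trimethoxyphenoxy)phenoxy]triisopropylsilane | COc1cc(OC)c(Oc2cc(OC)c(OC)c(O[Si](C(C)C)(C(C)C)C(C)C)c2)c(OC)c1 | intermediate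
24 | tetrabutylammonium 2,3-dimethoxy-5-(2,4,6-trimethoxyphenoxy)phenoxide | COc1cc(OC)c(Oc2cc(OC)c(OC)c([O-])c2)c(OC)c1.CCCC[N+](CCCC)(CCCC)CCCC | intermediate (not isolated)
25 | {2-[2,3-dimethoxy-5-(2,4,6-trimethoxyphenoxy)phenoxy]-4,5,6-trimethoxyphenoxy}triisopropylsilane | COc1cc(OC)c(Oc2cc(OC)c(OC)c(Oc3cc(OC)c(OC)c(OC)c3O[Si](C(C)C)(C(C)C)C(C)C)c2)c(OC)c1 | intermediate
26 | tetrabutylammonium phenoxide of the ring A–B–C trimer (25 without silyl group) | COc1cc(OC)c(Oc2cc(OC)c(OC)c(Oc3cc(OC)c(OC)c(OC)c3[O-])c2)c(OC)c1.CCCC[N+](CCCC)(CCCC)CCCC | intermediate (not isolated)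
27 | ring A–B–C–D–E pentamer, thirteen OMe, ring E ortho oxygen as TIPS ether | COc1cc(OC)c(Oc2cc(OC)c(OC)c(Oc3cc(OC)c(OC)c(OC)c3Oc3cc(OC)c(Oc4cc(OC)c(OC)c(OC)c4O[Si](C(C)C)(C(C)C)C(C)C)c(OC)c3)c2)c(OC)c1 | intermediate
28 | tetrabutylammonium phenoxide of the pentamer (27 without silyl group) | COc1cc(OC)c(Oc2cc(OC)c(OC)c(Oc3cc(OC)c(OC)c(OC)c3Oc3cc(OC)c(Oc4cc(OC)c(OC)c(OC)c4[O-])c(OC)c3)c2)c(OC)c1.CCCC[N+](CCCC)(CCCC)CCCC | intermediate (not isolated)
29 | ring A–B–C–D–E–F hexamer, fifteen OMe, ring F terminal oxygen as TIPS ether | COc1cc(OC)c(Oc2cc(OC)c(OC)c(Oc3cc(OC)c(OC)c(OC)c3Oc3cc(OC)c(Oc4cc(OC)c(OC)c(OC)c4Oc4cc(OC)c(OC)c(O[Si](C(C)C)(C(C)C)C(C)C)c4)c(OC)c3)c2)c(OC)c1 | intermediate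
30 | tetrabutylammonium phenoxide of the hexamer (29 without silyl group) | COc1cc(OC)c(Oc2cc(OC)c(OC)c(Oc3cc(OC)c(OC)c(OC)c3Oc3cc(OC)c(Oc4cc(OC)c(OC)c(OC)c4Oc4cc(OC)c(OC)c([O-])c4)c(OC)c3)c2)c(OC)c1.CCCC[N+](CCCC)(CCCC)CCCC | intermediate (not isolated)
31 | octadecamethyl ether of the target | COc1cc(OC)c(Oc2cc(OC)c(OC)c(Oc3cc(OC)c(OC)c(OC)c3Oc3cc(OC)c(Oc4cc(OC)c(OC)c(OC)c4Oc4cc(OC)c(OC)c(Oc5cc(OC)c(OC)c(OC)c5)c4)c(OC)c3)c2)c(OC)c1 | intermediate
32 | CNP0137585.0 | Oc1cc(O)c(Oc2cc(O)c(O)c(Oc3cc(O)c(O)c(O)c3Oc3cc(O)c(Oc4cc(O)c(O)c(O)c4Oc4cc(O)c(O)c(Oc5cc(O)c(O)c(O)c5)c4)c(O)c3)c2)c(O)c1 | target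

**Step count and risk**

Total steps: 16. Longest linear sequence: 9 (steps 2, 3, 4, 11, 12, 13, 14, 15, 16; the branch through steps 5, 6, 7, 9, 10, 13–16 is equally long).

Most likely to fail, step 9 (hindered, oxidisable phenoxide; possible transfer of TMP instead of the ortho-silyloxy aryl). Fallback, setting out from 12 (with 15) and returning at 18: the hindered ether is made by copper catalysis and the iodine is introduced afterwards. An Ullmann ether synthesis of 12 with syringol 15 (CuI, N,N-dimethylglycine, Cs2CO3, dioxane, 90 °C) gives 1,3-dimethoxy-2-[3,4,5-trimethoxy-2-(triisopropylsilyloxy)phenoxy]benzene F1. Sterically controlled borylation ([Ir(OMe)(cod)]2, dtbpy, B2pin2) at the only unflanked C–H, para to the ether oxygen of ring D, then gives 2-{3,5-dimethoxy-4-[3,4,5-trimethoxy-2-(triisopropylsilyloxy)phenoxy]phenyl}-4,4,5,5-tetramethyl-1,3,2-dioxaborolane F2. The CuI/KI/air iododeboronation used in step 3 converts this in the same pot into 18.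

Second, step 10 (peracid and electrophilic iodine next to the pentaoxygenated ring E). Fallback, setting out from 18 and returning at 20: the iodonium salt is assembled without any oxidant acting on 18. Stannylation of 18 (Pd(PPh3)4, a zerovalent palladium complex, (Bu3Sn)2, toluene, 100 °C) gives tributyl{3,5-dimethoxy-4-[3,4,5-trimethoxy-2-(triisopropylsilyloxy)phenoxy]phenyl}stannane F3. Ipso-destannylation by 2-(diacetoxyiodo)-1,3,5-trimethoxybenzene and TsOH·H2O (CH2Cl2–CF3CH2OH, 0 °C) then gives 20.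

Third, step 16 (eighteen cleavages at once and an air-sensitive product). Fallback, setting out from 31 and returning at 32: the free polyphenol is not purified as such. The crude product of the BBr3 reaction is peracetylated (Ac2O, pyridine, DMAP, argon) to the octadecaacetate of CNP0137585.0 F4, which is stable and is chromatographed on silica gel. It is then de-acetylated with hydrazine hydrate (MeCN–THF, 0 °C, argon) to 32.

**Further compounds**
F1 | step 9 | 1,3-dimethoxy-2-[3,4,5-trimethoxy-2-(triisopropylsilyloxy)phenoxy]benzene | COc1cccc(OC)c1Oc1cc(OC)c(OC)c(OC)c1O[Si](C(C)C)(C(C)C)C(C)C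
F2 | step 9 | 2-{3,5-dimethoxy-4-[3,4,5-trimethoxy-2-(triisopropylsilyloxy)phenoxy]phenyl}-4,4,5,5-tetramethyl-1,3,2-dioxaborolane | COc1cc(cc(OC)c1Oc1cc(OC)c(OC)c(OC)c1O[Si](C(C)C)(C(C)C)C(C)C)B1OC(C)(C)C(C)(C)O1
F3 | step 10 | tributyl{3,5-dimethoxy-4-[3,4,5-trimethoxy-2-(triisopropylsilyloxy)phenoxy]phenyl}stannane | CCCC[Sn](CCCC)(CCCC)c1cc(OC)c(Oc2cc(OC)c(OC)c(OC)c2O[Si](C(C)C)(C(C)C)C(C)C)c(OC)c1
F4 | step 16 | octadecaacetate of CNP0137585.0 | CC(=O)Oc1cc(OC(C)=O)c(Oc2cc(OC(C)=O)c(OC(C)=O)c(Oc3cc(OC(C)=O)c(OC(C)=O)c(OC(C)=O)c3Oc3cc(OC(C)=O)c(Oc4cc(OC(C)=O)c(OC(C)=O)c(OC(C)=O)c4Oc4cc(OC(C)=O)c(OC(C)=O)c(Oc5cc(OC(C)=O)c(OC(C)=O)c(OC(C)=O)c5)c4)c(OC(C)=O)c3)c2)c(OC(C)=O)c1
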